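## Analysis of the target

Brandisianin A 23 is an isoflavone, that is a chromen-4-one (benzo ring A fused to pyranone ring C) with an aryl ring B on C3. Ring A carries free hydroxyls at C5 and C7, the former hydrogen-bonded to the C4 carbonyl, and ring B carries methoxy groups at C2' and C5' and a 3-methylbut-2-enyl (prenyl) ether at C4'. There is no stereocentre, so the task is one of regiochemistry and of telling five oxygens apart. The sensitive sites are C2 of the pyranone (an acceptor that hard nucleophiles, secondary amines and strong bases open), the prenyl aryl ether (ionised by acid, rearranged by heat, destroyed by hydrogenation) and the electron-rich ring B. The difficulty is that three ring B oxygens must end as two methyl ethers and one prenyl ether while the two ring A oxygens end free, and that the C3–C1' bond joins the pyranone to a ring with an ortho substituent. The strategy rests on the oxygen pattern of ring B: the oxygens at C2' and C5' are para to each other and the oxygen at C4' is para to C1'. That is a 2-aryl-5-alkoxy-1,4-benzoquinone at the hydroquinone oxidation level, in which the two future methoxy oxygens are carbonyl oxygens and the future prenyl ether oxygen is an ether oxygen, and such a quinone is the ring-expansion product of a squarate-derived 4-alkynylcyclobutenone whose alkyne sits on C3 of the chromone.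

## Retrosynthetic reasoning

**23 from 22.** The two O–Si bonds on ring A are cut last. Silyl ethers are chosen for ring A because their cleavage needs neither acid nor hydrogenation, so it touches neither the prenyl ether nor the pyranone.

**22 from 20 and 21.** The O–C bond of the prenyl ether is cut next. The prenyl group must come in after the hydrogenolysis and after the heated step, so it is attached to the free 4'-phenol of 20 with 3-methylbut-2-en-1-ol 21 under neutral Mitsunobu conditions, at a stage where no other phenol is free.

**20 from 19.** The 4'-oxygen is carried as a benzyl ether. Benzyl survives the thermolysis (an allyl or prenyl enol ether on the four-membered ring would undergo Claisen rearrangement), survives reduction and methylation, and is removed by hydrogenolysis before the alkene of the prenyl group is present.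

**19 from 17 by way of 18.** The two methyl ethers are traced back to the two carbonyl oxygens of quinone 17. Reduction to hydroquinone 18 and O-methylation distinguish these oxygens from the benzyl ether oxygen by oxidation level alone, so no selective protection on ring B is needed.

**17 from 14 (key disconnection).** Ring B is opened at C1'–C2', which leads back to the 4-alkynyl-4-hydroxycyclobutenone 14. This cut is preferred over a cut at C3–C1' because it turns the hindered aryl–pyranone bond into an alkyne–pyranone bond and lets all three ring B oxygens come from one squarate. In the forward direction the four-membered ring must open to enynylketene 15, and the ketene carbon must close on the far alkyne carbon, not the near one. A conjugating group on the alkyne terminus does not help here; it stabilises the exocyclic radical or cation of the five-membered closure. This is accepted as the main risk of the route, and solvent, temperature and a cross-coupling fallback are planned around it.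

**14 from 7 and 12.** The bond between the carbinol carbon and the alkyne is cut. The acetylide 13 formed from 7 must add to the ketone carbonyl of 12 next to the benzyloxy-bearing carbon and not to the vinylogous ester carbonyl. That site of addition is what places the 4'-oxygen para to C1' in 17.

**12 from 8 and 9.** The benzyl semisquarate 12 comes from squaric acid 8 and two equivalents of benzyl alcohol 9 by way of diester 10, mono-reduction to 11, and acid-mediated loss of one benzyloxy group.

**7 from 4 and 5.** The alkyne–C3 bond is cut to the 3-iodochromone 4 and ethynyl(trimethyl)silane 5, joined by Sonogashira coupling to 6. The C–Si bond of 6 is then cleaved without touching the aryl O–Si bonds.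

**4 from 1.** The pyranone ring is cut at O1–C2 and C2–C3. Trihydroxyacetophenone 1 is silylated twice to 2, extended by one carbon to enaminone 3, and closed with iodination to 4. The one free ortho hydroxyl of 2 becomes O1.

## Alternatives that were turned down

Alternative 1: The pyranone is disconnected at C3–C4 and O1–C8a, with ring B complete from the start. The morpholine enamine A3 is C-acylated at its β-carbon by the acid chloride A2 . Here A3 is 4-[(E)-2-[2,5-dimethoxy-4-(3-methylbut-2-enyloxy)phenyl]ethenyl]morpholine and A2 is 2,4,6-trifluorobenzoyl chloride. After the amino group is exchanged for oxygen in aqueous base, the enolate oxygen displaces an ortho fluoride and gives the difluorochromone A1 , 3-[2,5-dimethoxy-4-(3-methylbut-2-enyloxy)phenyl]-5,7-difluorochromen-4-one.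
- For: it is convergent and short, the ring closure is a well-activated intramolecular substitution, and ring B needs no protecting group.
- Against: A1 has fluorine where 23 has hydroxyl at C5 and C7. Two aryl C–F bonds must be exchanged with alkoxide-type nucleophiles, which also attack C2 of the pyranone, and the oxygen must then be unmasked without acid or hydrogen because the prenyl ether is already present. With so electron-rich an aryl group on its double bond, A3 is also prone to hydrolysis and oxidation before A2 can acylate it.
- Comparison: this route reaches the isoflavone skeleton in fewer steps than the chosen route and has no ring-size question. The chosen route instead has every oxygen in place at the right oxidation level from the starting materials and introduces the prenyl group only when nothing harsh follows.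

Alternative 2: The disconnection is at C3–C1' and O1–C2. The enaminone A5 is oxidised at an anode together with the arene A6 . Here A5 is (E)-3-(dimethylamino)-1-[2-hydroxy-4,6-bis(pivaloyloxy)phenyl]prop-2-en-1-one and A6 is 1,4-dimethoxy-2-(3-methylbut-2-enyloxy)benzene. The α-carbon of A5 couples to an arene C–H of A6, and the ortho hydroxyl then closes the pyranone with loss of the amino group. The product is the bis-pivalate A4 , 3-[2,5-dimethoxy-4-(3-methylbut-2-enyloxy)phenyl]-5,7-bis(pivaloyloxy)chromen-4-one.
- For: it is the shortest route, needs no prefunctionalised ring B, and the innate reactivity of A6 points to the right carbon (para to the prenyloxy group and ortho to a methoxy group). The pivalates leave under mild base that spares the prenyl ether.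
- Against: nothing in the structures secures chemoselectivity at the anode. The radical cation of A6 can lose the prenyl group or dimerise, the fluorinated alcohol medium favours ionisation of the prenyl ether, and A4 is itself oxidisable. The free phenol of A5 is a further site of oxidation.
- Comparison: it is clearly stronger on step economy. The chosen route offers a thermal, unimolecular ring construction in which the prenyl ether is absent, so the uncertain step has only one competing pathway.

Alternative 3: The pyranone is disconnected at O1–C8a and C4–C4a. Fluoride generates an aryne from the silyl triflate A8 , 3,5-bis(methoxymethoxy)-2-(trimethylsilyl)phenyl trifluoromethanesulfonate. The enolate oxygen of the formylacetate A9 adds to it, and the resulting aryl anion closes on the ester carbonyl. Here A9 is methyl 2-[4-(allyloxy)-2,5-dimethoxyphenyl]-3-oxopropanoate. The product is the isoflavone A7 , 3-[4-(allyloxy)-2,5-dimethoxyphenyl]-5,7-bis(methoxymethoxy)chromen-4-one.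
- For: the alkoxy group next to the aryne directs the nucleophile to the remote aryne carbon, which maps correctly onto the 5,7-pattern, and the coupling is convergent.
- Against: an enolate such as that of A9 usually attacks an aryne through carbon and then inserts into the C–C bond, so O-arylation is the less likely course. A8 needs several steps. The acetal groups of A7 need acid for removal, so the allyl group must be exchanged for prenyl at a point where either the prenyl ether meets acid or the 7-hydroxyl competes in the alkylation.
- Comparison: its control of the ring A pattern is as good as in the chosen route and its length is similar. The chosen route has an endgame in which fluoride removes the ring A groups in the presence of the prenyl ether.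

Key step: step 10

Remark on the chemistry: 23 has no stereocentre. Compounds 11 and 14 each carry one carbinol stereocentre, are made and used as racemates, and lose that centre in steps 8 and 10.

## Route

Step 1
Reactants: 1 2',4',6'-trihydroxyacetophenone
Product: 2 1-[2-hydroxy-4,6-bis(triisopropylsilyloxy)phenyl]ethan-1-one
Conditions: iPr3SiCl (2.2 equiv), imidazole, DMF, 0 °C to rt
Reagents that add atoms: chlorotriisopropylsilane, CC(C)[Si](Cl)(C(C)C)C(C)C
Why: Phenol silylation; the hydroxyl para to the acetyl group and one ortho hydroxyl react, while the last ortho hydroxyl is held in the hydrogen bond to the carbonyl and is hindered, so the reaction should stop at the bis-silyl ether.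

Step 2
Reactants: 2 1-[2-hydroxy-4,6-bis(triisopropylsilyloxy)phenyl]ethan-1-one
Product: 3 (E)-3-(dimethylamino)-1-[2-hydroxy-4,6-bis(triisopropylsilyloxy)phenyl]prop-2-en-1-one
Conditions: Me2NCH(OMe)2, toluene, 90 °C
Reagents that add atoms: N,N-dimethylformamide dimethyl acetal, COC(OC)N(C)C
Why: Condensation of the methyl ketone with the amide acetal gives the E-enaminone with loss of methanol; the neutral conditions leave the aryl silyl ethers intact.

Step 3
Reactants: 3 (E)-3-(dimethylamino)-1-[2-hydroxy-4,6-bis(triisopropylsilyloxy)phenyl]prop-2-en-1-one
Product: 4 3-iodo-5,7-bis(triisopropylsilyloxy)chromen-4-one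
Conditions: I2, pyridine, CHCl3, rt
Reagents that add atoms: iodine, II
Why: Iodinative cyclisation of a 2-hydroxyaryl enaminone: iodination at the α-carbon gives an iminium ion, the phenol adds to it and the amine leaves, which closes the pyranone as the 3-iodochromone; pyridine buffers the acid so the silyl ethers should survive.

Step 4
Reactants: 4 3-iodo-5,7-bis(triisopropylsilyloxy)chromen-4-one; 5 ethynyl(trimethyl)silane
Product: 6 3-[(trimethylsilyl)ethynyl]-5,7-bis(triisopropylsilyloxy)chromen-4-one
Conditions: Pd(PPh3)2Cl2 (cat.), CuI (cat.), Et3N, THF, rt
Reagents that add atoms: none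
Why: Sonogashira coupling of a vinylogous-ester iodide, a reactive partner for oxidative addition; a tertiary amine is used because secondary amines open the pyranone at C2.

Step 5
Reactants: 6 3-[(trimethylsilyl)ethynyl]-5,7-bis(triisopropylsilyloxy)chromen-4-one
Product: 7 3-ethynyl-5,7-bis(triisopropylsilyloxy)chromen-4-one
Conditions: AgNO3 (0.1 equiv), MeOH/H2O/CH2Cl2, rt
Reagents that add atoms: none
Why: Silver-catalysed protiodesilylation is selective for the alkynyl C–Si bond; no alkoxide or fluoride is present, so the aryl O–Si bonds and the pyranone should be left alone.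

Step 6
Reactants: 8 squaric acid; 9 benzyl alcohol
Product: 10 3,4-bis(benzyloxy)cyclobut-3-ene-1,2-dione
Conditions: BnOH (2.5 equiv in all), toluene, reflux, Dean–Stark trap
Reagents that add atoms: benzyl alcohol (the second equivalent of 9), OCc1ccccc1
Why: Squaric acid is a strong vinylogous acid and catalyses its own esterification; each of its two acidic hydroxyls is exchanged for one molecule of the primary alcohol on azeotropic removal of water (vinylogous Fischer esterification), so two equivalents of 9 are taken up.

Step 7
Reactants: 10 3,4-bis(benzyloxy)cyclobut-3-ene-1,2-dione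
Product: 11 2,3-bis(benzyloxy)-4-hydroxycyclobut-2-en-1-one (racemic)
Conditions: LiAlH(OtBu)3, THF, −20 °C; then aqueous work-up
Reagents that add atoms: none
Why: 1,2-Reduction of one of the two equivalent vinylogous ester carbonyls by a hindered, mild hydride, which should stop at the hydroxycyclobutenone at low temperature; the carbinol centre forms racemic and is not needed.

Step 8
Reactants: 11 2,3-bis(benzyloxy)-4-hydroxycyclobut-2-en-1-one
Product: 12 3-(benzyloxy)cyclobut-3-ene-1,2-dione
Conditions: conc. aqueous HCl, CH2Cl2, rt
Reagents that add atoms: water, O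
Why: Acid ionises the allylic hydroxyl (lost as water) to an alkoxy-stabilised cyclobutenyl cation, water adds at the cationic carbon that bears a benzyloxy group, and loss of benzyl alcohol from the hemiketal unmasks the 1,2-dione. This is the known conversion of mono-reduced dialkyl squarates into semisquarate esters; in sum only benzyl alcohol is lost.

Step 9
Reactants: 7 3-ethynyl-5,7-bis(triisopropylsilyloxy)chromen-4-one; 12 3-(benzyloxy)cyclobut-3-ene-1,2-dione
Product: 14 3-(benzyloxy)-4-hydroxy-4-{[4-oxo-5,7-bis(triisopropylsilyloxy)chromen-3-yl]ethynyl}cyclobut-2-en-1-one (racemic), via lithium acetylide 13 (not isolated)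
Conditions: LiN(SiMe3)2, THF, −78 °C; then 12, THF, −78 °C; aqueous NH4Cl at −78 °C
Reagents that add atoms: none
Why: 1,2-Addition of a lithium acetylide to a semisquarate ester, which is known to take place at the ketone carbonyl next to the alkoxy-bearing carbon because the other carbonyl is deactivated as a vinylogous ester; the non-nucleophilic silylamide base and the low temperature should spare the pyranone, and the new carbinol centre is racemic and is lost in step 10.

Step 10
Reactants: 14 3-(benzyloxy)-4-hydroxy-4-{[4-oxo-5,7-bis(triisopropylsilyloxy)chromen-3-yl]ethynyl}cyclobut-2-en-1-one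
Product: 17 2-(benzyloxy)-5-[4-oxo-5,7-bis(triisopropylsilyloxy)chromen-3-yl]cyclohexa-2,5-diene-1,4-dione, via enynylketene 15 (not isolated), via phenoxyl-aryl diradical 16 (not isolated)
Conditions: toluene (0.01 M, degassed), 110 °C, argon
Reagents that add atoms: none
Why: This is a Moore rearrangement, the known thermal ring expansion of squarate-derived 4-alkynyl-4-hydroxycyclobutenones to 1,4-benzoquinones. Heating cleaves the bond between the carbonyl carbon and the carbinol carbon in a conrotatory 4π electrocyclic opening in which the donor hydroxyl rotates outward, so the alkynyl group ends up cis to the ketene arm in enynylketene 15. The ketene carbon then bonds to the far alkyne carbon, the one that bears the chromonyl group, in a 6-endo-dig closure that forms C1'–C2' and gives the aromatic diradical 16; transfer of the hydroxyl hydrogen to the aryl radical centre gives quinone 17. No stereocentre is formed and the carbinol centre of 14 is erased. Two selectivities are needed: the 2,5-substitution pattern, which is already fixed by the site of acetylide addition in step 9, and six- over five-membered closure, the latter being attack at the near alkyne carbon to an alkylidene cyclopentenedione. The second is not guaranteed by the substrate, because the conjugating chromonyl group can stabilise the exocyclic vinyl radical or cation of the five-ring path; what favours the quinone is the aromatic stabilisation of 16 and the unhindered oxygen terminus of the ketene. A non-polar solvent is chosen to disfavour the more polar, zwitterion-like five-ring channel, the temperature is kept at the minimum needed for ring opening, and high dilution under argon limits bimolecular reactions of 15 and 17.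

Step 11
Reactants: 17 2-(benzyloxy)-5-[4-oxo-5,7-bis(triisopropylsilyloxy)chromen-3-yl]cyclohexa-2,5-diene-1,4-dione
Product: 18 3-[4-(benzyloxy)-2,5-dihydroxyphenyl]-5,7-bis(triisopropylsilyloxy)chromen-4-one
Conditions: Na2S2O4, EtOAc/H2O, rt, argon
Reagents that add atoms: none
Why: Dithionite reduction of a 1,4-benzoquinone to the hydroquinone; the chromone carbonyl and the benzyl ether are not reduced, and the air-sensitive product is carried on at once.

Step 12
Reactants: 18 3-[4-(benzyloxy)-2,5-dihydroxyphenyl]-5,7-bis(triisopropylsilyloxy)chromen-4-one
Product: 19 3-[4-(benzyloxy)-2,5-dimethoxyphenyl]-5,7-bis(triisopropylsilyloxy)chromen-4-one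
Conditions: MeI, K2CO3, acetone (degassed), rt, argon
Reagents that add atoms: iodomethane, CI
Why: Williamson methylation of both phenols; anhydrous carbonate in acetone at room temperature is mild towards hindered aryl silyl ethers, and any reversible addition of the 2'-phenoxide to C2 is drained by irreversible O-methylation.

Step 13
Reactants: 19 3-[4-(benzyloxy)-2,5-dimethoxyphenyl]-5,7-bis(triisopropylsilyloxy)chromen-4-one
Product: 20 3-(4-hydroxy-2,5-dimethoxyphenyl)-5,7-bis(triisopropylsilyloxy)chromen-4-one
Conditions: H2 (1 atm), Pd/C, EtOAc, rt
Reagents that add atoms: none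
Why: Hydrogenolysis of the benzyl aryl ether; at one atmosphere, and stopped after one equivalent of hydrogen, the C2=C3 bond of the isoflavone should stay intact.

Step 14
Reactants: 20 3-(4-hydroxy-2,5-dimethoxyphenyl)-5,7-bis(triisopropylsilyloxy)chromen-4-one; 21 3-methylbut-2-en-1-ol
Product: 22 3-[2,5-dimethoxy-4-(3-methylbut-2-enyloxy)phenyl]-5,7-bis(triisopropylsilyloxy)chromen-4-one
Conditions: PPh3, iPrO2CN=NCO2iPr, THF, 0 °C to rt
Reagents that add atoms: none
Why: Mitsunobu etherification of the only free phenol with a primary allylic alcohol; substitution at the primary carbon gives the linear prenyl ether, and the neutral conditions leave the silyl ethers and the pyranone untouched.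

Step 15
Reactants: 22 3-[2,5-dimethoxy-4-(3-methylbut-2-enyloxy)phenyl]-5,7-bis(triisopropylsilyloxy)chromen-4-one
Product: 23 brandisianin A
Conditions: Bu4NF, AcOH, THF, 0 °C
Reagents that add atoms: none
Why: Fluoride cleaves both aryl O–Si bonds; acetic acid buffers the phenoxides, so the pyranone and the prenyl ether should not be affected.

## Compound list

1 | 2',4',6'-trihydroxyacetophenone | CC(=O)c1c(O)cc(O)cc1O | starting material
2 | 1-[2-hydroxy-4,6-bis(triisopropylsilyloxy)phenyl]ethan-1-one | CC(=O)c1c(O)cc(O[Si](C(C)C)(C(C)C)C(C)C)cc1O[Si](C(C)C)(C(C)C)C(C)C | intermediate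
3 | (E)-3-(dimethylamino)-1-[2-hydroxy-4,6-bis(triisopropylsilyloxy)phenyl]prop-2-en-1-one | CN(C)/C=C/C(=O)c1c(O)cc(O[Si](C(C)C)(C(C)C)C(C)C)cc1O[Si](C(C)C)(C(C)C)C(C)C | intermediate
4 | 3-iodo-5,7-bis(triisopropylsilyloxy)chromen-4-one | Ic1coc2cc(O[Si](C(C)C)(C(C)C)C(C)C)cc(O[Si](C(C)C)(C(C)C)C(C)C)c2c1=O | intermediate
5 | ethynyl(trimethyl)silane | C#C[Si](C)(C)C | starting material
6 | 3-[(trimethylsilyl)ethynyl]-5,7-bis(triisopropylsilyloxy)chromen-4-one | C[Si](C)(C)C#Cc1coc2cc(O[Si](C(C)C)(C(C)C)C(C)C)cc(O[Si](C(C)C)(C(C)C)C(C)C)c2c1=O | intermediate
7 | 3-ethynyl-5,7-bis(triisopropylsilyloxy)chromen-4-one | C#Cc1coc2cc(O[Si](C(C)C)(C(C)C)C(C)C)cc(O[Si](C(C)C)(C(C)C)C(C)C)c2c1=O | intermediate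
8 | squaric acid (3,4-dihydroxycyclobut-3-ene-1,2-dione) | OC1=C(O)C(=O)C1=O | starting material
9 | benzyl alcohol | OCc1ccccc1 | starting material
10 | 3,4-bis(benzyloxy)cyclobut-3-ene-1,2-dione | O=C1C(=O)C(OCc2ccccc2)=C1OCc1ccccc1 | intermediate
11 | 2,3-bis(benzyloxy)-4-hydroxycyclobut-2-en-1-one (racemic) | O=C1C(OCc2ccccc2)=C(OCc2ccccc2)C1O | intermediate
12 | 3-(benzyloxy)cyclobut-3-ene-1,2-dione | O=C1C=C(OCc2ccccc2)C1=O | intermediate
13 | lithium [4-oxo-5,7-bis(triisopropylsilyloxy)chromen-3-yl]acetylide (not isolated) | [Li]C#Cc1coc2cc(O[Si](C(C)C)(C(C)C)C(C)C)cc(O[Si](C(C)C)(C(C)C)C(C)C)c2c1=O | intermediate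
14 | 3-(benzyloxy)-4-hydroxy-4-{[4-oxo-5,7-bis(triisopropylsilyloxy)chromen-3-yl]ethynyl}cyclobut-2-en-1-one (racemic) | O=C1C=C(OCc2ccccc2)C1(O)C#Cc1coc2cc(O[Si](C(C)C)(C(C)C)C(C)C)cc(O[Si](C(C)C)(C(C)C)C(C)C)c2c1=O | intermediate
15 | (3Z)-3-(benzyloxy)-4-hydroxy-6-[4-oxo-5,7-bis(triisopropylsilyloxy)chromen-3-yl]hexa-1,3-dien-5-yn-1-one (enynylketene, not isolated) | O=C=C/C(OCc1ccccc1)=C(/O)C#Cc1coc2cc(O[Si](C(C)C)(C(C)C)C(C)C)cc(O[Si](C(C)C)(C(C)C)C(C)C)c2c1=O | intermediate
16 | 5-(benzyloxy)-4-hydroxy-2-[4-oxo-5,7-bis(triisopropylsilyloxy)chromen-3-yl]phenoxyl-3-yl diradical (radical centres at the phenoxyl oxygen and at ring carbon 3; not isolated) | [O]c1cc(OCc2ccccc2)c(O)[c]c1-c1coc2cc(O[Si](C(C)C)(C(C)C)C(C)C)cc(O[Si](C(C)C)(C(C)C)C(C)C)c2c1=O | intermediate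
17 | 2-(benzyloxy)-5-[4-oxo-5,7-bis(triisopropylsilyloxy)chromen-3-yl]cyclohexa-2,5-diene-1,4-dione | O=C1C=C(OCc2ccccc2)C(=O)C=C1c1coc2cc(O[Si](C(C)C)(C(C)C)C(C)C)cc(O[Si](C(C)C)(C(C)C)C(C)C)c2c1=O | intermediate
18 | 3-[4-(benzyloxy)-2,5-dihydroxyphenyl]-5,7-bis(triisopropylsilyloxy)chromen-4-one | Oc1cc(OCc2ccccc2)c(O)cc1-c1coc2cc(O[Si](C(C)C)(C(C)C)C(C)C)cc(O[Si](C(C)C)(C(C)C)C(C)C)c2c1=O | intermediate
19 | 3-[4-(benzyloxy)-2,5-dimethoxyphenyl]-5,7-bis(triisopropylsilyloxy)chromen-4-one | COc1cc(OCc2ccccc2)c(OC)cc1-c1coc2cc(O[Si](C(C)C)(C(C)C)C(C)C)cc(O[Si](C(C)C)(C(C)C)C(C)C)c2c1=O | intermediate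
20 | 3-(4-hydroxy-2,5-dimethoxyphenyl)-5,7-bis(triisopropylsilyloxy)chromen-4-one | COc1cc(O)c(OC)cc1-c1coc2cc(O[Si](C(C)C)(C(C)C)C(C)C)cc(O[Si](C(C)C)(C(C)C)C(C)C)c2c1=O | intermediate
21 | 3-methylbut-2-en-1-ol | CC(C)=CCO | starting material
22 | 3-[2,5-dimethoxy-4-(3-methylbut-2-enyloxy)phenyl]-5,7-bis(triisopropylsilyloxy)chromen-4-one | COc1cc(OCC=C(C)C)c(OC)cc1-c1coc2cc(O[Si](C(C)C)(C(C)C)C(C)C)cc(O[Si](C(C)C)(C(C)C)C(C)C)c2c1=O | intermediate
23 | brandisianin A, 3-[2,5-dimethoxy-4-(3-methylbut-2-enyloxy)phenyl]-5,7-dihydroxychromen-4-one | COc1cc(-c2coc3cc(O)cc(O)c3c2=O)c(OC)cc1OCC=C(C)C | target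

## Step count and least certain steps

Total step count: 15. Longest linear sequence: 12 steps (steps 1 to 5 and 9 to 15); the squarate branch (steps 6 to 8) joins at step 9.

**Step 10 (key step).** The most likely failure is closure of ketene 15 at the near alkyne carbon to a five-membered ring, because the chromonyl group can stabilise the exocyclic radical or cation formed on that path. Oligomerisation of the ketene or of the electron-poor quinone at higher concentration is a second possibility.
Fallback: ring B is brought in whole by Suzuki–Miyaura coupling, which is established for 3-iodochromones. Purchased 2,5-dimethoxyphenol F1 is benzylated (BnBr, K2CO3) to 2-(benzyloxy)-1,4-dimethoxybenzene F2. Bromination with N-bromosuccinimide should take place para to the benzyloxy group and give 1-(benzyloxy)-4-bromo-2,5-dimethoxybenzene F3. Bromine–lithium exchange (n-BuLi), triisopropyl borate and acidic work-up give [4-(benzyloxy)-2,5-dimethoxyphenyl]boronic acid F4. Coupling of F4 with iodochromone 4 (Pd(dppf)Cl2, K3PO4, dioxane/H2O, 60 °C) gives 19. The fallback sets out from 4 and comes back to the route at 19.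

**Step 9.** Deprotonation of the alkyne may be incomplete, or the base or the acetylide may attack the pyranone at C2 and open the ring. Some addition at the vinylogous ester carbonyl would give the wrong substitution pattern after step 10.
Fallback: the order of bond formation is reversed so that no chromonyl anion is needed. The lithium acetylide of 5 (n-BuLi, THF, −78 °C) is added to 12 to give 3-(benzyloxy)-4-hydroxy-4-[(trimethylsilyl)ethynyl]cyclobut-2-en-1-one F5. Silver-catalysed cleavage of the C–Si bond as in step 5 gives 3-(benzyloxy)-4-ethynyl-4-hydroxycyclobut-2-en-1-one F6. Sonogashira coupling of F6 with 4 (Pd(PPh3)2Cl2, CuI, Et3N, THF, rt) gives 14. The fallback sets out from 12 and comes back at 14.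

**Step 12.** A ring A silyl group may be lost through attack of carbonate or phenoxide at silicon, most likely at O7, which is para to the carbonyl; the freed phenol would then be methylated. The hydroquinone may also be reoxidised by traces of air under base.
Fallback: the Williamson alkylation of phenoxide salts is replaced by diazoalkane methylation of the phenols, which needs no metal carbonate and forms no metal phenoxide. Hydroquinone 18 is treated with (trimethylsilyl)diazomethane and iPr2NEt in MeCN/MeOH at rt to give 19. The fallback sets out from 18 and comes back at 19, and makes no new compound.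

**Step 5.** Cleavage of an aryl O–Si bond may compete with the alkynyl C–Si bond, or methanol may add to the pyranone if the medium turns basic.
Fallback: the silyl-protected alkyne is avoided altogether. Stille coupling of 4 with tributyl(ethynyl)stannane (Pd(PPh3)4, toluene, 80 °C) gives the terminal alkyne 7 directly under neutral conditions. The fallback sets out from 4 and comes back at 7, and makes no new compound.

## Further compounds

F1 | step 10 | 2,5-dimethoxyphenol (purchased) | COc1ccc(OC)c(O)c1
F2 | step 10 | 2-(benzyloxy)-1,4-dimethoxybenzene | COc1ccc(OC)c(OCc2ccccc2)c1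
F3 | step 10 | 1-(benzyloxy)-4-bromo-2,5-dimethoxybenzene | COc1cc(OCc2ccccc2)c(OC)cc1Br
F4 | step 10 | [4-(benzyloxy)-2,5-dimethoxyphenyl]boronic acid | COc1cc(OCc2ccccc2)c(OC)cc1B(O)O
F5 | step 9 | 3-(benzyloxy)-4-hydroxy-4-[(trimethylsilyl)ethynyl]cyclobut-2-en-1-one (racemic) | O=C1C=C(OCc2ccccc2)C1(O)C#C[Si](C)(C)C
F6 | step 9 | 3-(benzyloxy)-4-ethynyl-4-hydroxycyclobut-2-en-1-one (racemic) | O=C1C=C(OCc2ccccc2)C1(O)C#C
F0 | step 12 | none | none
F0 | step 5 | none | none
A1 | alternative 1 | 3-[2,5-dimethoxy-4-(3-methylbut-2-enyloxy)phenyl]-5,7-difluorochromen-4-one | COc1cc(-c2coc3cc(F)cc(F)c3c2=O)c(OC)cc1OCC=C(C)C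
A2 | alternative 1 | 2,4,6-trifluorobenzoyl chloride | O=C(Cl)c1c(F)cc(F)cc1F
A3 | alternative 1 | 4-[(E)-2-[2,5-dimethoxy-4-(3-methylbut-2-enyloxy)phenyl]ethenyl]morpholine | COc1cc(/C=C/N2CCOCC2)c(OC)cc1OCC=C(C)C
A4 | alternative 2 | 3-[2,5-dimethoxy-4-(3-methylbut-2-enyloxy)phenyl]-5,7-bis(pivaloyloxy)chromen-4-one | COc1cc(-c2coc3cc(OC(=O)C(C)(C)C)cc(OC(=O)C(C)(C)C)c3c2=O)c(OC)cc1OCC=C(C)C
A5 | alternative 2 | (E)-3-(dimethylamino)-1-[2-hydroxy-4,6-bis(pivaloyloxy)phenyl]prop-2-en-1-one | CN(C)/C=C/C(=O)c1c(O)cc(OC(=O)C(C)(C)C)cc1OC(=O)C(C)(C)C
A6 | alternative 2 | 1,4-dimethoxy-2-(3-methylbut-2-enyloxy)benzene | COc1ccc(OC)c(OCC=C(C)C)c1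
A7 | alternative 3 | 3-[4-(allyloxy)-2,5-dimethoxyphenyl]-5,7-bis(methoxymethoxy)chromen-4-one | C=CCOc1cc(OC)c(-c2coc3cc(OCOC)cc(OCOC)c3c2=O)cc1OC
A8 | alternative 3 | 3,5-bis(methoxymethoxy)-2-(trimethylsilyl)phenyl trifluoromethanesulfonate | COCOc1cc(OCOC)c([Si](C)(C)C)c(OS(=O)(=O)C(F)(F)F)c1
A9 | alternative 3 | methyl 2-[4-(allyloxy)-2,5-dimethoxyphenyl]-3-oxopropanoate | COC(=O)C(C=O)c1cc(OC)c(OCC=C)cc1OC
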